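(Readings and results are simulated for an exercise.)

The complex with two exchanged was the product I had to foretell, at 2.0 min, in flasks that differed in their charge of incoming ligand.

in all of them: starting complex 0.050 M
- gamma: incoming ligand 0.030 M; run made earlier
- delta: incoming ligand 0.18 M; run made earlier
- spring: incoming ligand 0.0250 M; time 2.0 min
- autumn: incoming ligand 0.0750 M; time 2.0 min
- summer: incoming ligand 0.150 M; time 2.0 min

| run | time / s | complex with two exchanged / % | starting complex / % |
|---|---|---|---|
| gamma | 10.0 | 2.5 | 84.3 |
| gamma | 12.0 | 2.7 | 84.0 |
| gamma | 20.0 | 1.6 | 79.9 |
| gamma | 30.0 | 2.0 | 77.6 |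
| gamma | 50.0 | 4.7 | 76.2 |
| gamma | 80.0 | 3.5 | 75.1 |
| delta | 15.0 | 41.4 | 27.9 |
| delta | 30.0 | 53.5 | 20.6 |
| delta | 40.0 | 60.0 | 18.1 |
| delta | 60.0 | 60.8 | 18.0 |
| delta | 80.0 | 63.9 | 14.9 |

(standard deviation of a reading: 1 percentage point)

- amount of complex with two exchanged at the end, in percent of the starting complex charged, for each flask in turn (spring, autumn, summer)

- the numbers in the tables scatter by 1 percentage point (one standard deviation)

I began with the bench count: each incoming ligand charged replaces one site, and the complex has two sites. The earlier runs refused it. In the delta run the charge covered both sites 1.80 times over, yet 14.9% of the starting complex stood at 80.0 s. So I counted what had arrived. With complex with one exchanged taken by difference, uptake per complex charged is one minus the starting complex plus the complex with two exchanged. The curves had flattened, so I let the last reading stand for each plateau. That gave an uptake of 28.4% of the complex charged in gamma and 149% in delta, which are 47.3% and 41.4% of the ligand charged. Their mean, 44.4%, is the taken share: ligand found on complex per ligand charged, as read.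

My rule was uptake equals taken share times the ratio of ligand to complex charged. It gave 0.665 equivalents for autumn and 1.33 for summer. The rule stops where uptake reaches the 2 sites, and summer stayed under that. Spring was charged at 0.833 of the gamma charge, just outside the runs, so I trusted it less there. My rule gives uptake, a different quantity from the forecast's.

The forecast judged that “both runs look essentially equilibrated by 2 min” and gave 4%, 23% and 53% for spring, autumn and summer.

    starting complex + incoming ligand → leaving ligand + complex with one exchanged (k = 0.890 M⁻¹ s⁻¹)
    complex with one exchanged + incoming ligand → leaving ligand + complex with two exchanged (k = 1.10 M⁻¹ s⁻¹)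
    incoming ligand ⇌ dormant form (K = 22.0, k = 0.0560 s⁻¹)

The flasks gave 3.19%, 20.8% and 54.2%, within the margin of the forecast. Yet autumn was still moving: incoming ligand, the limiting reagent, stood at 1.3% of its charge with 0.0370 M of dormant form beside it, and the product reached 46.1% after 20.0 min. Autumn's uptake of 0.741 equiv is a taken share of 49.4%. For summer, the part not taken, reckoned from 44.4%, is 0.0835 M, and summer held 0.0800 M of dormant form at 2.00 min.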